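**Retrosynthetic overview**
- The strategy rests on the unbranched chain C1–C9 between ring A (2,6-dihydroxyphenyl, on the C1 ketone) and ring B (guaiacyl, on C9). Ring B with C9–C8 is eugenol without its terminal CH2, C7–C3 are the five carbons of cyclopentene, and C2–C1 with ring A is an aryl vinyl ketone without its terminal CH2.
- After retro-removal of two MOM groups and retro-hydrogenation, C7=C8 and C2=C3 are cut in a single three-component ring-opening cross-metathesis that expels ethylene.
- The enone comes from resorcinol by bis-MOM protection, lithiation between the two oxygens, addition to acrolein and oxidation.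
- No ring is formed at any stage: rings A and B are bought, and the cyclopentene ring is opened.

Key step: step 4

Remark: the C7=C8 alkene of 10 is drawn E; some 7Z isomer is expected and does not matter because step 5 saturates this bond. Eugenol is used with its phenol free, since ruthenium carbene catalysts tolerate phenols.

**Step 1**
Reactants: 1 resorcinol
Product: 2 1,3-bis(methoxymethoxy)benzene
Conditions: MOMCl (2.5 equiv), iPr2NEt (3 equiv), CH2Cl2, 0 °C to rt
Reagents that add atoms: chloromethyl methyl ether (MOMCl), COCCl
Why: Williamson-type O-alkylation of both phenols by the reactive alpha-chloro ether under amine base should give the bis-MOM ether, whose acetal oxygens direct the lithiation of step 2.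

**Step 2**
Reactants: 2 1,3-bis(methoxymethoxy)benzene; 3 acrolein
Product: 6 racemic 1-[2,6-bis(methoxymethoxy)phenyl]prop-2-en-1-ol, via aryllithium 4 (not isolated), via lithium alkoxide 5 (not isolated)
Conditions: n-BuLi (1.1 equiv), THF, 0 °C; then 3, −78 °C; then H2O
Reagents that add atoms: none
Why: Directed ortho-metalation removes the C2 hydrogen flanked by both OMOM groups, and the aryllithium should add 1,2 to acrolein at low temperature; the carbinol centre forms racemic and is destroyed in step 3.

**Step 3**
Reactants: 6 racemic 1-[2,6-bis(methoxymethoxy)phenyl]prop-2-en-1-ol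
Product: 7 1-[2,6-bis(methoxymethoxy)phenyl]prop-2-en-1-one
Conditions: MnO2 (excess, activated), CH2Cl2, rt; used promptly as a solution
Reagents that add atoms: none
Why: MnO2 oxidation of an alcohol that is both benzylic and allylic should give the aryl vinyl ketone under neutral conditions that leave the MOM acetals intact.

**Step 4**
Reactants: 7 1-[2,6-bis(methoxymethoxy)phenyl]prop-2-en-1-one; 8 eugenol; 9 cyclopentene
Product: 10 (2E,7E)-1-[2,6-bis(methoxymethoxy)phenyl]-9-(4-hydroxy-3-methoxyphenyl)nona-2,7-dien-1-one
Conditions: RuCl2(H2IMes)(=CH-C6H4-2-OiPr) (second-generation Hoveyda-Grubbs catalyst, 5 mol% in two portions), 1,4-benzoquinone (10 mol%), 8 (1.5 equiv), 9 (5 equiv, 0.5 M), CH2Cl2, 40 °C, 7 (1.0 equiv) added over 4 h, Ar sweep through a −20 °C condenser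
Reagents that add atoms: none
Why: Proposed new method: the ruthenium carbene released from the catalyst engages the electron-rich terminal alkene of 8 first, giving Ru=CH-CH2Ar, which undergoes [2+2] cycloaddition to cyclopentene 9 and cycloreversion of the ruthenacyclobutane to open the ring (C7=C8 formed) and leave Ru=CH-(CH2)3-CH=CH-CH2Ar; the electron-poor enone 7 traps this alkylidene, forming the conjugated C2=C3 bond and Ru=CH2, which returns to 8 with loss of ethylene. The closest known reactions are ring-opening cross-metathesis of cyclopentene and other low-strain cycloalkenes with acrylates and vinyl ketones, and two-component cross-metathesis of eugenol with acrylates; the new element is the selective union of three components with two different chain ends. No ring is closed (the cyclopentene ring is opened) and no stereocentre is formed; the enone alkene should be E for thermodynamic reasons and the C7=C8 geometry is erased in step 5. The step needs hetero end-capping with exactly one cyclopentene unit: 7 forms no productive acyl-substituted carbene and does not homodimerise, so it only terminates chains begun at the eugenol end, and enone-capped ends are inert to secondary metathesis, whereas eugenol-only products (its homodimer, the bis-eugenol-capped diene) and the enone-capped terminal diene formed when Ru=CH2 opens 9 stay reactive and are drawn on toward 10 by the excess of 8. Cyclopentene is kept in excess over 8 to outrun direct coupling of 8 with 7, yet below the concentration at which its ring-opening oligomerisation becomes favourable (on the order of 1 M near room temperature); slow addition keeps 7 scarce so that enone-enone capping is rare, and 1,4-benzoquinone suppresses ruthenium-hydride isomerisation of the allyl group.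

**Step 5**
Reactants: 10 (2E,7E)-1-[2,6-bis(methoxymethoxy)phenyl]-9-(4-hydroxy-3-methoxyphenyl)nona-2,7-dien-1-one
Product: 11 1-[2,6-bis(methoxymethoxy)phenyl]-9-(4-hydroxy-3-methoxyphenyl)nonan-1-one
Conditions: H2 (1 atm), Pd/C, EtOAc, rt, stopped at full alkene consumption
Reagents that add atoms: none
Why: Heterogeneous catalytic hydrogenation should saturate the conjugated and the isolated disubstituted alkene while the hindered di-ortho-substituted aryl ketone, the MOM acetals and the phenol persist in a neutral aprotic solvent; it precedes MOM removal because a free ortho-hydroxy enone would cyclise to a chromanone by oxa-Michael addition.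

**Step 6**
Reactants: 11 1-[2,6-bis(methoxymethoxy)phenyl]-9-(4-hydroxy-3-methoxyphenyl)nonan-1-one
Product: 12 1-(2,6-dihydroxyphenyl)-9-(4-hydroxy-3-methoxyphenyl)nonan-1-one (target)
Conditions: HCl (aq, cat.), MeOH, 45 °C
Reagents that add atoms: none
Why: Acid-catalysed acetal exchange with methanol should cleave both aryl MOM ethers, and the saturated chain offers the liberated ortho-phenols no site for cyclisation.

**Compound list**
1 | resorcinol | Oc1cccc(O)c1 | starting material
2 | 1,3-bis(methoxymethoxy)benzene | COCOc1cccc(OCOC)c1 | intermediate
3 | acrolein | C=CC=O | starting material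
4 | 2-lithio-1,3-bis(methoxymethoxy)benzene | [Li]c1c(OCOC)cccc1OCOC | intermediate (not isolated)
5 | lithium 1-[2,6-bis(methoxymethoxy)phenyl]prop-2-en-1-olate | [Li+].[O-]C(C=C)c1c(OCOC)cccc1OCOC | intermediate (not isolated)
6 | racemic 1-[2,6-bis(methoxymethoxy)phenyl]prop-2-en-1-ol | C=CC(O)c1c(OCOC)cccc1OCOC | intermediate
7 | 1-[2,6-bis(methoxymethoxy)phenyl]prop-2-en-1-one | C=CC(=O)c1c(OCOC)cccc1OCOC | intermediate
8 | eugenol (4-allyl-2-methoxyphenol) | C=CCc1ccc(O)c(OC)c1 | starting material
9 | cyclopentene | C1=CCCC1 | starting material
10 | (2E,7E)-1-[2,6-bis(methoxymethoxy)phenyl]-9-(4-hydroxy-3-methoxyphenyl)nona-2,7-dien-1-one | COc1cc(C/C=C/CCC/C=C/C(=O)c2c(OCOC)cccc2OCOC)ccc1O | intermediate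
11 | 1-[2,6-bis(methoxymethoxy)phenyl]-9-(4-hydroxy-3-methoxyphenyl)nonan-1-one | COc1cc(CCCCCCCCC(=O)c2c(OCOC)cccc2OCOC)ccc1O | intermediate
12 | 1-(2,6-dihydroxyphenyl)-9-(4-hydroxy-3-methoxyphenyl)nonan-1-one | COc1cc(CCCCCCCCC(=O)c2c(O)cccc2O)ccc1O | target

**Step count and risks**
Total step count: 6. Longest linear sequence: 6 steps (1 to 2 to 6 to 7 to 10 to 11 to 12).

Steps most likely to fail:

1. Step 4. The partners may scramble statistically: 8 may couple directly with 7 without cyclopentene insertion, several cyclopentene units may insert, two enones may cap one chain, and the allyl group may migrate to a propenyl group. Each of these lowers the share of the hetero-capped single-insertion diene and makes chromatographic separation harder. The fallback uses known two-component chemistry, sets out from 2 and comes back at 11. Compound 2 is lithiated to 4 as in step 2, and 4 is added to commercial oct-7-enal (C=CCCCCCC=O) with aqueous quench to give 1-[2,6-bis(methoxymethoxy)phenyl]oct-7-en-1-ol F1. Dess-Martin periodinane in CH2Cl2 should give 1-[2,6-bis(methoxymethoxy)phenyl]oct-7-en-1-one F2. Ordinary cross-metathesis of F2 with an excess of eugenol 8 (same ruthenium catalyst, 1,4-benzoquinone, CH2Cl2, 40 °C) should give (E)-1-[2,6-bis(methoxymethoxy)phenyl]-9-(4-hydroxy-3-methoxyphenyl)non-7-en-1-one F3. Hydrogenation of F3 under the conditions of step 5 returns to 11.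

2. Step 3. The electron-poor vinyl ketone may polymerise or take up nucleophiles during oxidation, filtration and concentration. The fallback stores the enone in masked form, sets out from 2 and comes back at 7. Compound 2 is lithiated to 4 as in step 2, and 4 is acylated with N-methoxy-N-methylacetamide to give 1-[2,6-bis(methoxymethoxy)phenyl]ethan-1-one F4. Its lithium enolate (LiN(iPr)2, THF, −78 °C) is aminomethylated with dimethylmethylideneammonium iodide (Mannich reaction) to give 3-(dimethylamino)-1-[2,6-bis(methoxymethoxy)phenyl]propan-1-one F5, which can be stored. MeI converts it into 3-[2,6-bis(methoxymethoxy)phenyl]-N,N,N-trimethyl-3-oxopropan-1-aminium iodide F6. Elimination with aqueous NaHCO3 in CH2Cl2 releases 7 as a dried solution that is fed directly into step 4.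

3. Step 5. Hydrogenation may run on past the alkenes, reducing the aryl ketone to the benzylic alcohol or further, or it may stall at the hindered conjugated alkene. The fallback replaces catalytic hydrogenation by diimide transfer, sets out from 10 and comes back at 11. Diimide generated from dipotassium azodicarboxylate (KO2C-N=N-CO2K) and AcOH in MeOH at rt, used in excess, should saturate both C=C bonds by concerted syn hydrogen transfer. It cannot reduce the C=O group or cleave the MOM acetals.

**Further compounds**
F1 | step 4 | 1-[2,6-bis(methoxymethoxy)phenyl]oct-7-en-1-ol | C=CCCCCCC(O)c1c(OCOC)cccc1OCOC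
F2 | step 4 | 1-[2,6-bis(methoxymethoxy)phenyl]oct-7-en-1-one | C=CCCCCCC(=O)c1c(OCOC)cccc1OCOC
F3 | step 4 | (E)-1-[2,6-bis(methoxymethoxy)phenyl]-9-(4-hydroxy-3-methoxyphenyl)non-7-en-1-one | COc1cc(C/C=C/CCCCCC(=O)c2c(OCOC)cccc2OCOC)ccc1O
F4 | step 3 | 1-[2,6-bis(methoxymethoxy)phenyl]ethan-1-one | CC(=O)c1c(OCOC)cccc1OCOC
F5 | step 3 | 3-(dimethylamino)-1-[2,6-bis(methoxymethoxy)phenyl]propan-1-one | CN(C)CCC(=O)c1c(OCOC)cccc1OCOC
F6 | step 3 | 3-[2,6-bis(methoxymethoxy)phenyl]-N,N,N-trimethyl-3-oxopropan-1-aminium iodide | C[N+](C)(C)CCC(=O)c1c(OCOC)cccc1OCOC.[I-]
F0 | step 5 | none | none
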